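# Proposed total synthesis of CNP0325163.2 (51) by transannular Michael closure of a cyclodecenedione

## The problem

CNP0325163.2 (51) is a trans-fused clerodane. Ring A (C1–C5, C10) carries an equatorial C1 hydroxyl and the 4(18)-methylene. Ring B (C5–C10) carries four contiguous stereocentres (C6–C9). C9 bears the C11 carbinol that leads to a β-substituted butenolide.

Eight stereocentres must be set. C5 and C9 are methyl-bearing quaternary carbons, 1,3-diaxial across ring B. C8 is a tertiary carbinol next to C9, so two adjacent fully substituted carbons must be made where no hydrogen-versus-substituent bias exists.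

Once C8 and C9 exist they can steer C5 and C10 through ring conformation. In the decalin the two axial methyl groups shield the β face, so external reagents reach C1, C6 and C7 from the α face. That is the wrong face for the hydrogens at C1 and C7. The equatorial oxygens at C1, C6 and C7 therefore need thermodynamic or internally delivered reduction.

The five oxygens end in four states: free secondary (C1), acetate (C6), isobutyrate (C7 and C11), free tertiary (C8). This demands an order of events more than a set of protecting groups.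

Sensitive groups:
- the exocyclic alkene (no hydrogenation, ozone or strong acid);
- the butenolide (no strong base, hydride or electron-transfer reagent);
- esters next to free hydroxyls (acyl migration).

The enabling feature is the ring-fusion bond C5–C10. It joins C10, α to the C1 oxygen, to C5, β to the C7 oxygen. Read as a Michael retron it opens rings A and B together and leaves a cyclodec-5-ene-1,7-dione in which only C8 and C9 are stereogenic.

## Retrosynthesis

**Butenolide (51 ⇒ 50 ⇒ 49).** The C13=C14 bond and the C15–O16 ester bond are cut: ring-closing metathesis of acrylate 50, made from the 2-substituted allylic alcohol 49. A furan or finished butenolide would not survive the reductions that precede it. The forward steps must ignore the hindered C4 methylene and acylate only the primary allylic hydroxyl.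

**C1 carbinol and the isobutyrates (49 ⇒ 48 ⇒ 47 ⇒ 46 ⇒ 45).** The C1–H bond and the two isobutyrate C–O bonds are cut. The C1 ketone is kept as the protecting group of the C1 oxygen: C7 and C11 are acylated in 46 while C1 cannot react. The ketone in 47 is then reduced by single-electron transfer to the equatorial alcohol 48. Hydride would give the axial epimer.

**C11–C12 (45 ⇒ 40 + 42).** The bond next to the carbinol is cut to aldehyde 40 and the 2-(alkoxymethyl)allyl unit of 42. A chiral allylborane sets C11 by reagent control. Aldol or furylmethyl additions would rest on substrate control at a neopentyl aldehyde. Aldehyde 40 is simpler by the whole side chain.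

**Ring B oxygens (40 ⇒ 39 ⇒ 38 ⇒ 37 ⇒ 35 ⇒ 34 ⇒ 33).** The C6–O and C7–H bonds are cut. The C7 ketone left by the key step serves to oxygenate C6.
- Electrophiles reach C6 only from the α face, so the oxygen is introduced without stereochemical demand (34) and corrected through the non-enolisable 6,7-dione 35.
- Hydride adds to C6 from the α face, and the new 6β-hydroxyl delivers hydride to C7 (37).
- Oxidation of the two PMB ethers of 37 closes the C8 ether onto O7 as a cyclic acetal and frees O11 (38). O6 is thereby left alone for the acetate.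

**C4 methylene and the C1 mask (33 ⇒ 32 ⇒ 30).** The C4=C18 bond is cut (Wittig). The C1 ketone of 30 is reduced for the time being so that only C7 can enolise; the later Dess–Martin step returns it.

**Ring fusion (30 ⇒ 29).** The C5–C10 bond is cut. The transannular Michael addition of the C10 enolate to the C5=C6–C7 enone of the ten-membered enedione 29 forms both rings and sets C5 and C10. Stepwise annulation would have to build the C5 quaternary centre and the C1 and C7 oxygens separately. The forward reaction must select the enone face set by C8 and C9.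

**Macrocycle (29 ⇒ 28 ⇒ 27).** The C6–C7 bond is cut: Nozaki–Hiyama–Kishi closure of iodoalkene–aldehyde 27. The E geometry is fixed beforehand and the aldehyde reacts in the presence of the C1 ketone. Olefination or metathesis closures would leave the trisubstituted alkene geometry open.

**Oxidation levels (27 ⇒ 26 ⇒ 24 ⇒ 23).** The C1 ketone comes from the C10=C1 alkene of 23 by hydroboration and oxidation; the C7 aldehyde comes from the ester.

**C8–C9 (23 ⇒ 20 ⇒ 19 + 16).** The bond between the two fully substituted carbons is cut: Ireland–Claisen rearrangement of lactate ester 20. Both centres derive from two alkene geometries and one carbinol centre. Addition to a C8 ketone would have to tell a methyl from a methylene group. Alcohol 19 and acid 16 are simple.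

**Fragments.**
- 19 ⇒ 18 ⇒ 8 + 13 (acylation of an alkenyl Grignard reagent, then CBS reduction).
- 8 ⇒ 7 ⇒ 5 ⇒ 4 ⇒ 3 ⇒ 1 + 2.
- 13 ⇒ 11 ⇒ 9.
- 16 ⇒ 14 + 15.
- 42 ⇒ 41 + 15.

## Roads not taken

**Alternative 1:** A labdane 8,9-epoxide from the chiral pool is opened at C9 with BF3·OEt2. A cascade of 1,2-shifts (C10 methyl to C9, H5 to C10, C4 methyl to C5) and proton loss gives A1. No ring is closed and no skeletal bond to a new fragment is made.
- Merits: the decalin, C5, C9, C10, the 8-hydroxyl and the exocyclic alkene arrive in one step from a cheap terpenoid. This is far shorter than the 18 steps the chosen plan needs to reach 30.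
- Weak points: the cation can stop after the first or second shift (halimane-type alkenes). A1 has no oxygen at C1, C6 or C11. C11 could be reached by ester enolate oxidation, but C1 is an unactivated methylene with no neighbouring handle. C6 would again need a C7 ketone.
- Comparison: in step count to the bicycle this road is better. The chosen plan sets against it that the C1 and C7 carbonyls are the very groups that make its ring-forming step work, so the two hardest oxygens are in place in 30.

**Alternative 2:** The C9–C10 bond is cut. Anodic oxidation of a silyl dienol ether and attack by C10 of a ring-A silyl enol ether closes ring B and gives A2.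
- Merits: A2 holds the C1 ketone, the exocyclic alkene and a 7,8-alkene. Dihydroxylation from the open α face would give the cis-7,8-diol of the target in one step, which the chosen plan reaches only through steps 21–24.
- Weak points: the coupling joins a quaternary carbon to a tertiary one between two electron-rich partners. The face of C9 is decided only by a remote C5 centre that must first be made enantioselectively. The exocyclic alkene is itself oxidisable at the anode. The C11 ester must still be converted into a carbinol with a carbon chain. C6 would need allylic oxidation.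
- Comparison: ring-B oxidation is more direct here. The chosen plan forms its quaternary centre by a two-electron reaction with closer precedent and under reversible conditions, and keeps the C7 ketone for C6.

**Alternative 3:** The C8–C9 bond is cut. An aluminium Lewis acid opens a C9–C11 epoxide on a ring-A-fused cycloheptane; C8 migrates from C11 to C9, contracting the ring to ring B and leaving C11 as the aldehyde of A3.
- Merits: the shift is stereospecific. A3 carries the C1 oxygen, the C4 ketone, the protected 7,8-diol and the C11 aldehyde, and so is closer to 51 than 30 is.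
- Weak points: the migrating carbon bears an oxygen and migrates poorly, so hydride shift or ring-A bond shift compete. The fused seven-membered precursor has as many stereocentres as the product. A3 has no carbonyl next to C6, so the C6 acetate has no entry.
- Comparison: functional-group readiness at C1, C4 and C11 is better. The chosen plan sets against it the C7 ketone for C6 and a precursor whose only stereocentres are C8 and C9.

Key step: step 18

## Route

Assumption: α and β refer to the usual clerodane drawing (ring A left, C10 above C5). Centres that are destroyed later are carried as mixtures (α-carbon of 16 and 20, C1 of 26, C7 of 28, acetal carbon of 38–40 and 45). C1 and C6 of 31–34 are drawn as the epimers expected from α-face attack. PMB is 4-methoxybenzyl.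

Step 1
Reactants: 1 methyl 4-chloro-4-oxobutanoate; 2 bis(trimethylsilyl)acetylene
Product: 3 methyl 4-oxo-6-(trimethylsilyl)hex-5-ynoate
Conditions: AlCl3, CH2Cl2, 0 °C
Reagents that add atoms: none
Why: Friedel–Crafts-type acylation of the bis-silylalkyne with ipso loss of one silyl group; the ester is inert and the product carries C1–C6.

Step 2
Reactants: 3 methyl 4-oxo-6-(trimethylsilyl)hex-5-ynoate
Product: 4 methyl 3-[2-(trimethylsilylethynyl)-1,3-dioxolan-2-yl]propanoate
Conditions: (Me3SiOCH2)2, Me3SiOTf (cat.), CH2Cl2, −78 to −20 °C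
Reagents that add atoms: 1,2-bis(trimethylsilyloxy)ethane, C[Si](C)(C)OCCO[Si](C)(C)C
Why: Noyori ketalisation under aprotic conditions avoids conjugate addition of the diol to the ynone; the ketal keeps C4 out of conjugation in the key step.

Step 3
Reactants: 4 methyl 3-[2-(trimethylsilylethynyl)-1,3-dioxolan-2-yl]propanoate
Product: 5 methyl 3-(2-ethynyl-1,3-dioxolan-2-yl)propanoate
Conditions: K2CO3 (cat.), MeOH, rt
Reagents that add atoms: none
Why: Methanolysis of the alkynyl C–Si bond; ketal and methyl ester are stable.

Step 4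
Reactants: 5 methyl 3-(2-ethynyl-1,3-dioxolan-2-yl)propanoate
Product: 7 methyl 3-{2-[(E)-1-iodoprop-1-en-2-yl]-1,3-dioxolan-2-yl}propanoate, via alkenyl(dimethyl)alane 6 (not isolated)
Conditions: Me3Al, Cp2ZrCl2 (20 mol %), CH2Cl2, 0 °C; then I2, THF, −30 to 0 °C
Reagents that add atoms: trimethylaluminium, C[Al](C)C; iodine, II
Why: Negishi zirconium-catalysed carboalumination adds methyl and aluminium syn, with methyl on the internal carbon (C5); iodinolysis with retention gives the E iodide (C4 trans to I). The ester should survive Me3Al at 0 °C.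

Step 5
Reactants: 7 methyl 3-{2-[(E)-1-iodoprop-1-en-2-yl]-1,3-dioxolan-2-yl}propanoate
Product: 8 N-methoxy-N-methyl-3-{2-[(E)-1-iodoprop-1-en-2-yl]-1,3-dioxolan-2-yl}propanamide
Conditions: MeNH(OMe)·HCl, i-PrMgCl, THF, −20 °C
Reagents that add atoms: N,O-dimethylhydroxylamine hydrochloride, CNOC.Cl
Why: Direct ester-to-Weinreb-amide exchange through the magnesium amide; at −20 °C the alkenyl iodide should not undergo exchange.

Step 6
Reactants: 9 prop-2-yn-1-ol
Product: 11 (Z)-3-iodo-2-methylprop-2-en-1-ol, via cyclic alkenylmagnesium alkoxide 10 (not isolated)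
Conditions: MeMgBr, CuI (10 mol %), THF, −10 °C to rt; then I2, −10 °C
Reagents that add atoms: methylmagnesium bromide, C[Mg]Br; iodine, II
Why: Duboudin copper-catalysed anti carbomagnesiation; magnesium chelated by the alkoxide ends cis to CH2O, and iodinolysis with retention gives the Z iodide (I cis to CH2OH).

Step 7
Reactants: 11 (Z)-3-iodo-2-methylprop-2-en-1-ol; 12 4-methoxybenzyl chloride
Product: 13 (Z)-1-iodo-3-(4-methoxybenzyloxy)-2-methylprop-1-ene
Conditions: NaH, n-Bu4NI (cat.), THF/DMF, 0 °C to rt
Reagents that add atoms: none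
Why: Williamson etherification. A benzyl-type ether is chosen because a silyl ether cis to the later carbon–metal bond would migrate to carbon.

Step 8
Reactants: 14 2-bromopropanoic acid (racemic); 15 4-methoxybenzyl alcohol
Product: 16 2-(4-methoxybenzyloxy)propanoic acid (racemic)
Conditions: NaH (2.2 equiv), THF, 0 to 60 °C; then aq. HCl
Reagents that add atoms: none
Why: Williamson substitution of the α-bromo carboxylate by the alkoxide; the racemate suffices because this centre becomes the enolate carbon in step 12.

Step 9
Reactants: 13 (Z)-1-iodo-3-(4-methoxybenzyloxy)-2-methylprop-1-ene; 8 N-methoxy-N-methyl-3-{2-[(E)-1-iodoprop-1-en-2-yl]-1,3-dioxolan-2-yl}propanamide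
Product: 18 (Z)-6-(4-methoxybenzyloxy)-5-methyl-1-{2-[(E)-1-iodoprop-1-en-2-yl]-1,3-dioxolan-2-yl}hex-4-en-3-one, via alkenylmagnesium chloride 17 (not isolated)
Conditions: i-PrMgCl·LiCl, THF, 0 °C; then 8, −20 °C to rt
Reagents that add atoms: none
Why: Iodine–magnesium exchange with retention of geometry, then Weinreb ketone synthesis (C1–C10 bond); the chelated tetrahedral intermediate prevents over-addition. The alkenyl iodide of 8 should not exchange with an alkenylmagnesium species.

Step 10
Reactants: 18 (Z)-6-(4-methoxybenzyloxy)-5-methyl-1-{2-[(E)-1-iodoprop-1-en-2-yl]-1,3-dioxolan-2-yl}hex-4-en-3-one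
Product: 19 (S,Z)-6-(4-methoxybenzyloxy)-5-methyl-1-{2-[(E)-1-iodoprop-1-en-2-yl]-1,3-dioxolan-2-yl}hex-4-en-3-ol
Conditions: (R)-2-methyl-CBS-oxazaborolidine (20 mol %), BH3·SMe2, THF, −30 °C
Reagents that add atoms: none
Why: Corey–Bakshi–Shibata reduction; the trisubstituted alkenyl group acts as the large substituent, so the (R)-catalyst should give the (S)-carbinol at C1, the centre that is relayed to C8 and C9 in step 12.

Step 11
Reactants: 19 (S,Z)-6-(4-methoxybenzyloxy)-5-methyl-1-{2-[(E)-1-iodoprop-1-en-2-yl]-1,3-dioxolan-2-yl}hex-4-en-3-ol; 16 2-(4-methoxybenzyloxy)propanoic acid (racemic)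
Product: 20 allylic ester of 19 with 16 (C1 S; α-carbon of the acyl part as a mixture)
Conditions: DCC, DMAP (cat.), CH2Cl2, 0 °C to rt
Reagents that add atoms: none
Why: Steglich esterification of a secondary allylic alcohol; the acyl α-centre need not be controlled.

Step 12
Reactants: 20 allylic ester of 19 with 16
Product: 23 methyl ester with C8 and C9 set: methyl 2-(PMB-oxy)-2-methyl-3-methyl-3-(PMB-oxymethyl)alk-4E-enoate bearing the C2–C6 ketal–iodoalkene chain, via silyl ketene acetal 21 (not isolated), via carboxylic acid 22 (not isolated)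
Conditions: LiN(i-Pr)2, Me3SiCl, Et3N, THF, −78 to 50 °C; aq. HCl; then Me3SiCHN2, MeOH/toluene, 0 °C
Reagents that add atoms: trimethylsilyldiazomethane, C[Si](C)(C)C=[N+]=[N-]
Why: Ireland–Claisen rearrangement of a lactate ester. Lithium chelation between the enolate oxygen and the PMB ether fixes the ketene acetal geometry (OSi cis to OPMB). In the chair transition state the C2 chain is equatorial, so the (S)-C1 centre and the Z alkene (CH2OPMB axial, methyl equatorial) give C8 and C9 as in the target, with a new E C10=C1 alkene. The acid is methylated for handling.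

Step 13
Reactants: 23 methyl ester with C8 and C9 set
Product: 24 primary alcohol at C7 (C8 OPMB; C9 CH2OPMB; E C10=C1 alkene)
Conditions: i-Bu2AlH, CH2Cl2, −78 to 0 °C
Reagents that add atoms: none
Why: Ester reduction; the alkenyl iodide, ketal and ethers tolerate the aluminium hydride at low temperature.

Step 14
Reactants: 24 primary alcohol at C7
Product: 26 C1,C7-diol (C1 carbinol as a mixture), via bis(9-BBN) adduct 25 (not isolated)
Conditions: 9-BBN (3 equiv), THF, 50 °C; then H2O2, aq. NaOAc, 0 °C
Reagents that add atoms: hydrogen peroxide, OO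
Why: Hydroboration–oxidation; boron goes to C1, the alkene carbon remote from quaternary C9. The trisubstituted iodoalkene should be too hindered and deactivated to react with 9-BBN.

Step 15
Reactants: 26 C1,C7-diol
Product: 27 C1-keto C7-aldehyde (open-chain iodoalkene keto-aldehyde)
Conditions: Dess–Martin periodinane, NaHCO3, CH2Cl2, rt
Reagents that add atoms: none
Why: Neutral oxidation of both hydroxyls in one operation; the aldehyde has no α-hydrogen, and buffered conditions avoid aldol reactions of the 1,5-dicarbonyl.

Step 16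
Reactants: 27 C1-keto C7-aldehyde
Product: 28 ten-membered (E)-7-hydroxy-cyclodec-5-en-1-one with the C4 ketal (C7 carbinol as a mixture)
Conditions: CrCl2 (divalent chromium, 8 equiv), NiCl2 (2 mol %), DMSO/THF, rt, 2 mM
Reagents that add atoms: none
Why: Intramolecular Nozaki–Hiyama–Kishi reaction forms C6–C7. The alkenylchromium species adds to aldehydes and not to ketones, the E geometry is retained, and high dilution favours the ten-membered ring.

Step 17
Reactants: 28 ten-membered (E)-7-hydroxy-cyclodec-5-en-1-one
Product: 29 ten-membered (E)-enedione: C1 and C7 ketones, C4 ethylene ketal, C5 methyl on the E C5=C6 alkene, C8 methyl and OPMB, C9 methyl and CH2OPMB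
Conditions: Dess–Martin periodinane, NaHCO3, CH2Cl2, rt
Reagents that add atoms: none
Why: Oxidation of the allylic alcohol gives the enone; both C7 epimers converge.

Step 18
Reactants: 29 ten-membered (E)-enedione
Product: 30 trans-decalin-1,7-dione: C4 ethylene ketal, 5β-methyl, 10α-H, 8β-methyl-8α-OPMB, 9β-methyl-9α-CH2OPMB
Conditions: t-BuOK (0.2 equiv), t-BuOH/THF, 0 °C to rt
Reagents that add atoms: none
Why: tert-Butoxide enolises the C1 ketone reversibly towards C2 and C10. Only the C10 enolate has an electrophile within reach; it adds through C10 to C5, the β-carbon of the E-enone, and the resulting C7 enolate is protonated at C6. The closest known reaction type is the base-mediated transannular Michael closure of macrocyclic keto-enones to fused bicycles. Ring A (C1–C5, C10) closes in a 6-(enolendo)-exo-trig mode and ring B (C5–C10) in a 6-(enolexo)-endo-trig mode, both allowed. C5 is controlled by C8 and C9: in the chair–chair transition state the C9 methyl and the C8 ether oxygen take the axial sites and CH2OPMB and the C8 methyl the equatorial ones, so C10 attacks the enone face that places the C5 methyl syn to the C9 methyl; the other face would force CH2OPMB and the C8 methyl axial. C10 is set thermodynamically, because it remains enolisable next to the C1 ketone and the trans fusion (H10 anti to the C5 methyl) is expected to be favoured. The step needs regioselectivity (the C2 enolate can only revert), chemoselectivity against transannular aldol addition to C7 (reversible) and face selectivity at C5 (secured by conformation only). The ketal keeps C4 out of conjugation, so C5 is the only electrophilic carbon.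

Step 19
Reactants: 30 trans-decalin-1,7-dione
Product: 32 1-hydroxy-decalin-4,7-dione (1β-OH expected; C8 OPMB; C9 CH2OPMB), via C1 carbinol ketal 31 (not isolated)
Conditions: NaBH4, MeOH/CH2Cl2, −40 °C; then 1 M HCl, THF, rt
Reagents that add atoms: water, O
Why: Chemoselective hydride reduction of the C1 ketone. The C7 ketone lies between two quaternary carbons and under two syn-axial methyl groups and should not react. The C1 configuration is irrelevant because step 22 returns the ketone. Acid then hydrolyses the strained ketal.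

Step 20
Reactants: 32 1-hydroxy-decalin-4,7-dione
Product: 33 1-hydroxy-4(18)-methylene-decalin-7-one
Conditions: Ph3PCH3Br, t-BuOK, toluene, 90 °C
Reagents that add atoms: methyltriphenylphosphonium bromide, C[P+](c1ccccc1)(c1ccccc1)c1ccccc1.[Br-]
Why: Wittig methylenation of the C4 ketone under forcing conditions, as used for ketones next to quaternary carbons; the far more hindered C7 ketone is expected to be only enolised.

Step 21
Reactants: 33 1-hydroxy-4(18)-methylene-decalin-7-one
Product: 34 1,6-dihydroxy-4(18)-methylene-decalin-7-one (6α-OH expected)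
Conditions: KN(SiMe3)2 (3 equiv), THF, −78 °C; then 2-(phenylsulfonyl)-3-phenyloxaziridine
Reagents that add atoms: 2-(phenylsulfonyl)-3-phenyloxaziridine, O=S(=O)(c1ccccc1)N1OC1c1ccccc1
Why: Davis hydroxylation of the C7 enolate, the only enolate possible once C1 is an alkoxide (C8 has no hydrogen). The oxidant should approach C6 anti to the axial C5 methyl; this configuration is erased in step 22.

Step 22
Reactants: 34 1,6-dihydroxy-4(18)-methylene-decalin-7-one
Product: 35 4(18)-methylene-decalin-1,6,7-trione
Conditions: Dess–Martin periodinane, NaHCO3, CH2Cl2, rt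
Reagents that add atoms: none
Why: Both secondary alcohols are oxidised: the C1 ketone returns and C6 becomes part of a 1,2-dione that cannot enolise (C5 and C8 are quaternary).

Step 23
Reactants: 35 4(18)-methylene-decalin-1,6,7-trione
Product: 37 6β,7α-dihydroxy-4(18)-methylene-decalin-1-one (C8 OPMB; C9 CH2OPMB), via 6β-hydroxy-7-ketone 36 (not isolated)
Conditions: NaBH4 (0.3 equiv), MeOH/CH2Cl2, −78 °C; then AcOH, Me4NBH(OAc)3, MeCN, −30 to 0 °C
Reagents that add atoms: none
Why: The activated 1,2-dione is reduced before the isolated C1 ketone. Hydride adds to C6 axially from the α face, anti to the adjacent axial C5 methyl, while C7 is blocked on both faces; this gives the equatorial 6β-alcohol. Saksena–Evans reduction then delivers hydride to C7 from the C6-bound acetoxyborohydride, bypassing the axial methyl groups, to give the trans-diequatorial diol and leave the C1 ketone untouched.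

Step 24
Reactants: 37 6β,7α-dihydroxy-4(18)-methylene-decalin-1-one
Product: 38 7,8-O-(4-methoxybenzylidene) acetal with free 6β-OH and C11-OH (C1 ketone)
Conditions: DDQ (2.5 equiv), 4 Å MS, CH2Cl2, 0 °C; then pH 7 buffer
Reagents that add atoms: none
Why: Oxidation of the C8 PMB ether gives an oxocarbenium ion that is trapped by the cis 7α-hydroxyl as a five-membered acetal (the Oikawa–Yonemitsu reaction). The C11 PMB ether has no such neighbour and is cleaved on work-up. O6 is thus differentiated from O7 without a separate protection step.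

Step 25
Reactants: 38 7,8-O-(4-methoxybenzylidene) acetal with free 6β-OH and C11-OH
Product: 39 C11 aldehyde with free 6β-OH
Conditions: TEMPO (cat.), PhI(OAc)2, CH2Cl2, rt
Reagents that add atoms: none
Why: Oxoammonium oxidation selects the primary over the hindered secondary alcohol; the aldehyde has no α-hydrogen.

Step 26
Reactants: 39 C11 aldehyde with free 6β-OH
Product: 40 6β-acetoxy C11 aldehyde (7,8-acetal; C1 ketone)
Conditions: Ac2O, DMAP, pyridine, CH2Cl2, rt
Reagents that add atoms: acetic anhydride, CC(=O)OC(C)=O
Why: Acetylation of the only free hydroxyl installs the C6 acetate of the target.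

Step 27
Reactants: 41 3-chloro-2-(chloromethyl)prop-1-ene; 15 4-methoxybenzyl alcohol
Product: 42 2-(chloromethyl)-3-(4-methoxybenzyloxy)prop-1-ene
Conditions: NaH, THF, 0 °C to rt (41 in excess)
Reagents that add atoms: none
Why: Mono-etherification of the bis-allylic chloride; excess dichloride suppresses the diether.

Step 28
Reactants: 40 6β-acetoxy C11 aldehyde; 42 2-(chloromethyl)-3-(4-methoxybenzyloxy)prop-1-ene
Product: 45 (11R)-homoallylic alcohol with the C12–C13(=CH2)–C16H2OPMB chain, via allylmagnesium chloride 43 (not isolated), via allyldiisopinocampheylborane 44 (not isolated)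
Conditions: Mg, THF, 0 °C; (+)-Ipc2BOMe, Et2O, −78 to 0 °C; then 40, −78 °C; H2O2, aq. NaOAc
Reagents that add atoms: none
Why: Brown allylboration with a 2-substituted allyl group through a closed chair transition state. The borane from (+)-Ipc2BOMe (made from (−)-α-pinene) should add to the Re face and give 11R by reagent control. The aldehyde reacts at −78 °C while the hindered C1 ketone and the acetate do not, and the buffered peroxide work-up spares the acetate.

Step 29
Reactants: 45 (11R)-homoallylic alcohol with the 7,8-acetal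
Product: 46 7α,8α,11-triol (6β-OAc; C1 ketone; C16 OPMB)
Conditions: AcOH/H2O/THF (3:1:1), 40 °C
Reagents that add atoms: none
Why: Mild acid hydrolysis of the benzylidene-type acetal; the PMB ether, the acetate and the 1,1-disubstituted alkenes should survive, and acyl migration is slow under acid.

Step 30
Reactants: 46 7α,8α,11-triol
Product: 47 7,11-bis(isobutyrate) (6β-OAc; 8α-OH; C1 ketone)
Conditions: (i-PrCO)2O, DMAP, Et3N, CH2Cl2, rt to 40 °C
Reagents that add atoms: isobutyric anhydride, CC(C)C(=O)OC(=O)C(C)C
Why: Both secondary hydroxyls are acylated; the tertiary C8 hydroxyl does not react, and the C1 oxygen is protected as the ketone.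

Step 31
Reactants: 47 7,11-bis(isobutyrate) with C1 ketone
Product: 48 1α-alcohol (equatorial) with all three esters in place
Conditions: SmI2 (divalent samarium), H2O, THF, 0 °C
Reagents that add atoms: none
Why: Single-electron reduction, like dissolving-metal reduction, gives the more stable carbinol: the oxygen-bound samarium takes the equatorial site, away from the C5 and C9 methyl groups, before C-protonation. Hydride would come from the α face and give the axial 1β-alcohol. Simple esters and isolated alkenes are not reduced under these conditions.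

Step 32
Reactants: 48 1α-alcohol with C16 OPMB
Product: 49 C16 primary allylic alcohol
Conditions: DDQ, CH2Cl2/pH 7 buffer, 0 °C
Reagents that add atoms: none
Why: Oxidative PMB cleavage under buffered conditions; esters, alkenes and free hydroxyls are tolerated.

Step 33
Reactants: 49 C16 primary allylic alcohol
Product: 50 C16 acrylate
Conditions: acryloyl chloride, i-Pr2NEt, CH2Cl2, −78 °C
Reagents that add atoms: acryloyl chloride, C=CC(=O)Cl
Why: The primary allylic hydroxyl is acylated before the hindered secondary C1 hydroxyl (flanked by the C9 substituents) and the tertiary C8 hydroxyl.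

Step 34
Reactants: 50 C16 acrylate
Product: 51 CNP0325163.2
Conditions: RuCl2(=CHPh)(H2IMes)(PCy3) (second-generation Grubbs catalyst, 5 mol %), CH2Cl2, 40 °C
Reagents that add atoms: none
Why: Ring-closing metathesis of the acrylate with the 1,1-disubstituted C13 alkene gives the β-substituted butenolide and ethene. The C4 methylene, next to a quaternary carbon, should not take part.

## Compound list

1 | methyl 4-chloro-4-oxobutanoate | COC(=O)CCC(=O)Cl | starting material
2 | bis(trimethylsilyl)acetylene | C[Si](C)(C)C#C[Si](C)(C)C | starting material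
3 | methyl 4-oxo-6-(trimethylsilyl)hex-5-ynoate | COC(=O)CCC(=O)C#C[Si](C)(C)C | intermediate
4 | methyl 3-[2-(trimethylsilylethynyl)-1,3-dioxolan-2-yl]propanoate | COC(=O)CCC1(OCCO1)C#C[Si](C)(C)C | intermediate
5 | methyl 3-(2-ethynyl-1,3-dioxolan-2-yl)propanoate | COC(=O)CCC1(OCCO1)C#C | intermediate
6 | dimethyl{(E)-2-[2-(3-methoxy-3-oxopropyl)-1,3-dioxolan-2-yl]prop-1-enyl}alane | COC(=O)CCC1(OCCO1)/C(C)=C/[Al](C)C | intermediate (not isolated)
7 | methyl 3-{2-[(E)-1-iodoprop-1-en-2-yl]-1,3-dioxolan-2-yl}propanoate | COC(=O)CCC1(OCCO1)/C(C)=C/I | intermediate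
8 | N-methoxy-N-methyl-3-{2-[(E)-1-iodoprop-1-en-2-yl]-1,3-dioxolan-2-yl}propanamide | CON(C)C(=O)CCC1(OCCO1)/C(C)=C/I | intermediate
9 | prop-2-yn-1-ol | C#CCO | starting material
10 | cyclic (Z)-alkenylmagnesium alkoxide (4-methyl-2,5-dihydro-1,2-oxamagnesole) | CC1=C[Mg]OC1 | intermediate (not isolated)
11 | (Z)-3-iodo-2-methylprop-2-en-1-ol | OC/C(C)=C\I | intermediate
12 | 4-methoxybenzyl chloride | COc1ccc(CCl)cc1 | starting material
13 | (Z)-1-iodo-3-(4-methoxybenzyloxy)-2-methylprop-1-ene | COc1ccc(COC/C(C)=C\I)cc1 | intermediate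
14 | 2-bromopropanoic acid (racemic) | CC(Br)C(=O)O | starting material
15 | 4-methoxybenzyl alcohol | COc1ccc(CO)cc1 | starting material
16 | 2-(4-methoxybenzyloxy)propanoic acid (racemic) | CC(OCc1ccc(OC)cc1)C(=O)O | intermediate
17 | (Z)-[3-(4-methoxybenzyloxy)-2-methylprop-1-enyl]magnesium chloride | COc1ccc(COC/C(C)=C\[Mg]Cl)cc1 | intermediate (not isolated)
18 | (Z)-6-(4-methoxybenzyloxy)-5-methyl-1-{2-[(E)-1-iodoprop-1-en-2-yl]-1,3-dioxolan-2-yl}hex-4-en-3-one | COc1ccc(COC/C(C)=C\C(=O)CCC2(OCCO2)/C(C)=C/I)cc1 | intermediate
19 | (S,Z)-6-(4-methoxybenzyloxy)-5-methyl-1-{2-[(E)-1-iodoprop-1-en-2-yl]-1,3-dioxolan-2-yl}hex-4-en-3-ol | COc1ccc(COC/C(C)=C\[C@@H](O)CCC2(OCCO2)/C(C)=C/I)cc1 | intermediate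
20 | 2-(4-methoxybenzyloxy)propanoate ester of 19 (C1 S; acyl α-carbon mixed) | COc1ccc(COC/C(C)=C\[C@@H](OC(=O)C(C)OCc2ccc(OC)cc2)CCC2(OCCO2)/C(C)=C/I)cc1 | intermediate
21 | chelation-derived trimethylsilyl ketene acetal of 20 (OSi cis to OPMB) | COc1ccc(COC/C(C)=C\[C@@H](O/C(O[Si](C)(C)C)=C(/OCc2ccc(OC)cc2)C)CCC2(OCCO2)/C(C)=C/I)cc1 | intermediate (not isolated)
22 | Claisen acid: C7 acid, C8 (methyl, OPMB), C9 (methyl, CH2OPMB), E C10=C1 alkene, C2–C3–C4 ketal–C5(Me)=C6HI chain | OC(=O)[C@@](C)(OCc1ccc(OC)cc1)[C@@](C)(COCc1ccc(OC)cc1)/C=C/CCC1(OCCO1)/C(C)=C/I | intermediate (not isolated)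
23 | methyl ester of 22 | COC(=O)[C@@](C)(OCc1ccc(OC)cc1)[C@@](C)(COCc1ccc(OC)cc1)/C=C/CCC1(OCCO1)/C(C)=C/I | intermediate
24 | C7 primary alcohol from 23 | OC[C@@](C)(OCc1ccc(OC)cc1)[C@@](C)(COCc1ccc(OC)cc1)/C=C/CCC1(OCCO1)/C(C)=C/I | intermediate
25 | bis(9-BBN) adduct: O7-borinate and C1-borane | C1CCC2CCCC1B2OC[C@@](C)(OCc1ccc(OC)cc1)[C@@](C)(COCc1ccc(OC)cc1)CC(CCC1(OCCO1)/C(C)=C/I)B1C2CCCC1CCC2 | intermediate (not isolated)
26 | C1,C7-diol (C1 mixed) | OC[C@@](C)(OCc1ccc(OC)cc1)[C@@](C)(COCc1ccc(OC)cc1)CC(O)CCC1(OCCO1)/C(C)=C/I | intermediate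
27 | C1-keto C7-aldehyde with the E iodoalkene | O=C[C@@](C)(OCc1ccc(OC)cc1)[C@@](C)(COCc1ccc(OC)cc1)CC(=O)CCC1(OCCO1)/C(C)=C/I | intermediate
28 | ten-membered (E)-7-hydroxy-enone: C1 ketone, C4 ketal, C7 carbinol (mixed) | O=C1CCC2(OCCO2)/C(C)=C/C(O)[C@@](C)(OCc2ccc(OC)cc2)[C@@](C)(COCc2ccc(OC)cc2)C1 | intermediate
29 | ten-membered (E)-enedione: C1 and C7 ketones, C4 ketal, C8 (methyl, OPMB), C9 (methyl, CH2OPMB) | O=C1CCC2(OCCO2)/C(C)=C/C(=O)[C@@](C)(OCc2ccc(OC)cc2)[C@@](C)(COCc2ccc(OC)cc2)C1 | intermediate
30 | trans-decalin-1,7-dione: C4 ketal, 5β-methyl, 10α-H, 8α-OPMB, 9α-CH2OPMB | C12(OCCO1)CCC(=O)[C@@H]3[C@]2(C)CC(=O)[C@@](C)(OCc1ccc(OC)cc1)[C@@]3(C)COCc1ccc(OC)cc1 | intermediate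
31 | 1β-hydroxy-decalin-7-one with the C4 ketal | C12(OCCO1)CC[C@@H](O)[C@@H]3[C@]2(C)CC(=O)[C@@](C)(OCc1ccc(OC)cc1)[C@@]3(C)COCc1ccc(OC)cc1 | intermediate (not isolated)
32 | 1β-hydroxy-decalin-4,7-dione | O=C1CC[C@@H](O)[C@@H]2[C@]1(C)CC(=O)[C@@](C)(OCc1ccc(OC)cc1)[C@@]2(C)COCc1ccc(OC)cc1 | intermediate
33 | 1β-hydroxy-4(18)-methylene-decalin-7-one | C=C1CC[C@@H](O)[C@@H]2[C@]1(C)CC(=O)[C@@](C)(OCc1ccc(OC)cc1)[C@@]2(C)COCc1ccc(OC)cc1 | intermediate
34 | 1β,6α-dihydroxy-4(18)-methylene-decalin-7-one | C=C1CC[C@@H](O)[C@@H]2[C@]1(C)[C@@H](O)C(=O)[C@@](C)(OCc1ccc(OC)cc1)[C@@]2(C)COCc1ccc(OC)cc1 | intermediate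
35 | 4(18)-methylene-decalin-1,6,7-trione | C=C1CCC(=O)[C@@H]2[C@]1(C)C(=O)C(=O)[C@@](C)(OCc1ccc(OC)cc1)[C@@]2(C)COCc1ccc(OC)cc1 | intermediate
36 | 6β-hydroxy-4(18)-methylene-decalin-1,7-dione | C=C1CCC(=O)[C@@H]2[C@]1(C)[C@H](O)C(=O)[C@@](C)(OCc1ccc(OC)cc1)[C@@]2(C)COCc1ccc(OC)cc1 | intermediate (not isolated)
37 | 6β,7α-dihydroxy-4(18)-methylene-decalin-1-one (8α-OPMB, 9α-CH2OPMB) | C=C1CCC(=O)[C@@H]2[C@]1(C)[C@H](O)[C@@H](O)[C@@](C)(OCc1ccc(OC)cc1)[C@@]2(C)COCc1ccc(OC)cc1 | intermediate
38 | 7α,8α-O-(4-methoxybenzylidene) acetal, 6β-OH, C11-OH, C1 ketone | C=C1CCC(=O)[C@@H]2[C@]1(C)[C@H](O)[C@H]1OC(c3ccc(OC)cc3)O[C@@]1(C)[C@@]2(C)CO | intermediate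
39 | C11 aldehyde, 6β-OH, 7,8-acetal | C=C1CCC(=O)[C@@H]2[C@]1(C)[C@H](O)[C@H]1OC(c3ccc(OC)cc3)O[C@@]1(C)[C@@]2(C)C=O | intermediate
40 | C11 aldehyde, 6β-OAc, 7,8-acetal | C=C1CCC(=O)[C@@H]2[C@]1(C)[C@H](OC(C)=O)[C@H]1OC(c3ccc(OC)cc3)O[C@@]1(C)[C@@]2(C)C=O | intermediate
41 | 3-chloro-2-(chloromethyl)prop-1-ene | C=C(CCl)CCl | starting material
42 | 2-(chloromethyl)-3-(4-methoxybenzyloxy)prop-1-ene | C=C(CCl)COCc1ccc(OC)cc1 | intermediate
43 | {2-[(4-methoxybenzyloxy)methyl]allyl}magnesium chloride | C=C(C[Mg]Cl)COCc1ccc(OC)cc1 | intermediate (not isolated)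
44 | B-{2-[(4-methoxybenzyloxy)methyl]allyl}diisopinocampheylborane (isopinocampheyl groups from (−)-α-pinene) | C=C(COCc1ccc(OC)cc1)CB([C@H]1C[C@H]2C[C@@H]([C@@H]1C)C2(C)C)[C@H]1C[C@H]2C[C@@H]([C@@H]1C)C2(C)C | intermediate (not isolated)
45 | (11R)-homoallylic alcohol: 6β-OAc, 7,8-acetal, C1 ketone, C12–C13(=CH2)–CH2OPMB | C=C1CCC(=O)[C@@H]2[C@]1(C)[C@H](OC(C)=O)[C@H]1OC(c3ccc(OC)cc3)O[C@@]1(C)[C@@]2(C)[C@@H](CC(=C)COCc1ccc(OC)cc1)O | intermediate
46 | 7α,8α,11-triol: 6β-OAc, C1 ketone | C=C1CCC(=O)[C@@H]2[C@]1(C)[C@H](OC(C)=O)[C@@H](O)[C@@](C)(O)[C@@]2(C)[C@@H](CC(=C)COCc1ccc(OC)cc1)O | intermediate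
47 | 7,11-bis(isobutyrate): 6β-OAc, 8α-OH, C1 ketone | C=C1CCC(=O)[C@@H]2[C@]1(C)[C@H](OC(C)=O)[C@@H](OC(=O)C(C)C)[C@@](C)(O)[C@@]2(C)[C@@H](CC(=C)COCc1ccc(OC)cc1)OC(=O)C(C)C | intermediate
48 | 1α-alcohol of 47 | C=C1CC[C@H](O)[C@@H]2[C@]1(C)[C@H](OC(C)=O)[C@@H](OC(=O)C(C)C)[C@@](C)(O)[C@@]2(C)[C@@H](CC(=C)COCc1ccc(OC)cc1)OC(=O)C(C)C | intermediate
49 | C16 primary allylic alcohol | C=C1CC[C@H](O)[C@@H]2[C@]1(C)[C@H](OC(C)=O)[C@@H](OC(=O)C(C)C)[C@@](C)(O)[C@@]2(C)[C@@H](CC(=C)CO)OC(=O)C(C)C | intermediate
50 | C16 acrylate | C=C1CC[C@H](O)[C@@H]2[C@]1(C)[C@H](OC(C)=O)[C@@H](OC(=O)C(C)C)[C@@](C)(O)[C@@]2(C)[C@@H](CC(=C)COC(=O)C=C)OC(=O)C(C)C | intermediate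
51 | CNP0325163.2 | C=C1CC[C@H](O)[C@@H]2[C@]1(C)[C@H](OC(C)=O)[C@@H](OC(=O)C(C)C)[C@@](C)(O)[C@@]2(C)[C@@H](CC1=CC(=O)OC1)OC(=O)C(C)C | target

## Step count and least certain steps

Total: 34 steps. Longest linear sequence: 30 steps (steps 1–5, 9–26, 28–34).

**Step 18 (key step).** The conjugate addition may take the other face of the enone (C5 methyl anti to the C9 methyl), or the ring fusion may settle cis, because only the conformation of the ten-membered ring links C8 and C9 to C5. Fallback: enamine activation in place of the enolate. From 29, pyrrolidine and acetic acid in acetonitrile should form the C1 enamine of the enedione F1 reversibly. Its C10 terminus adds to C5 through a neutral, more compact transition state (Stork enamine Michael addition) to give the enamine of the decalin dione F2. Aqueous acetic acid hydrolyses F2 and the route is rejoined at 30.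

**Step 12.** The rearrangement joins two fully substituted carbons. Slow [3,3] shift with ketene loss, or leakage through a boat transition state that erodes the C8/C9 ratio, are the likely failures. Fallback: an ester-enolate [2,3]-Wittig rearrangement. From 19, O-alkylation with methyl 2-bromopropanoate (NaH, THF) gives the α-allyloxy ester F3. LiN(i-Pr)2 at −78 °C should shift the allyl group from oxygen to C8 through a five-membered transition state, on the same allyl face as in the Claisen route, to give the tertiary α-hydroxy ester F4; its C8/C9 relation would have to be established. 4-Methoxybenzyl trichloroacetimidate with La(OTf)3 then gives 23.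

**Step 23.** Hydride may add to the C7 carbonyl first, which would lead to the diaxial diol, or may also reduce the C1 ketone. Fallback: electron transfer in place of hydride. From 35, SmI2 (2 equiv) in THF/MeOH at −78 °C should reduce only the 1,2-dione to its enediolate. Protonation at the less hindered C6 from the α face gives 36, which is taken on with Me4NBH(OAc)3 as before to 37. No new compound arises.

**Step 24.** The benzylic cation at O8 may be hydrolysed before O7 closes the acetal, or the cation at O11 may be trapped by O7. Fallback: separate the two events. From 37, DDQ in wet CH2Cl2 removes both PMB ethers to give the 6β,7α,8α,11-tetraol F5. 4-Methoxybenzaldehyde dimethyl acetal with camphorsulfonic acid then forms the acetal on the only cis-1,2-diol and returns 38.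

**Step 31.** Protonation under kinetic control may give the axial 1β-alcohol, and the new hydroxyl may take the acyl group from O11 if the medium turns basic. Fallback: hydride reduction with inversion. From 47, NaBH4 should give the axial 1β-alcohol F6 by α-face attack. A Mitsunobu reaction with chloroacetic acid (PPh3, diisopropyl azodicarboxylate) inverts C1 to the 1α-chloroacetate F7. Thiourea with NaHCO3 in ethanol removes the chloroacetyl group in the presence of the other esters and gives 48.

## Further compounds

F1 | step 18 | C1 pyrrolidine enamine (C1=C10) of enedione 29 | C1(N3CCCC3)CCC2(OCCO2)/C(C)=C/C(=O)[C@@](C)(OCc2ccc(OC)cc2)[C@@](C)(COCc2ccc(OC)cc2)C=1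
F2 | step 18 | C1 pyrrolidine enamine (C1=C2) of decalin dione 30 | C12(OCCO1)CC=C(N4CCCC4)[C@@H]3[C@]2(C)CC(=O)[C@@](C)(OCc1ccc(OC)cc1)[C@@]3(C)COCc1ccc(OC)cc1
F3 | step 12 | methyl 2-(allyloxy)propanoate ether of 19 (C1 S) | COc1ccc(COC/C(C)=C\[C@@H](OC(C)C(=O)OC)CCC2(OCCO2)/C(C)=C/I)cc1
F4 | step 12 | methyl ester with free C8 hydroxyl (C8 and C9 as in 23) | COC(=O)[C@@](C)(O)[C@@](C)(COCc1ccc(OC)cc1)/C=C/CCC1(OCCO1)/C(C)=C/I
F0 | step 23 | none | none
F5 | step 24 | 6β,7α,8α,11-tetrahydroxy-4(18)-methylene-decalin-1-one | C=C1CCC(=O)[C@@H]2[C@]1(C)[C@H](O)[C@@H](O)[C@@](C)(O)[C@@]2(C)CO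
F6 | step 31 | 1β-alcohol epimer of 48 | C=C1CC[C@@H](O)[C@@H]2[C@]1(C)[C@H](OC(C)=O)[C@@H](OC(=O)C(C)C)[C@@](C)(O)[C@@]2(C)[C@@H](CC(=C)COCc1ccc(OC)cc1)OC(=O)C(C)C
F7 | step 31 | 1α-chloroacetate of 48 | C=C1CC[C@H](OC(=O)CCl)[C@@H]2[C@]1(C)[C@H](OC(C)=O)[C@@H](OC(=O)C(C)C)[C@@](C)(O)[C@@]2(C)[C@@H](CC(=C)COCc1ccc(OC)cc1)OC(=O)C(C)C
A1 | alternative 1 | 8-hydroxy-7-(tert-butyldimethylsilyloxy)-cleroda-4(18)-ene C12 methyl ester | C=C1CCC[C@@H]2[C@]1(C)C[C@@H](O[Si](C)(C)C(C)(C)C)[C@@](C)(O)[C@@]2(C)CC(=O)OC
A2 | alternative 2 | 1-oxo-cleroda-4(18),7-diene C11 methyl ester | C=C1CCC(=O)[C@@H]2[C@]1(C)CC=C(C)[C@@]2(C)C(=O)OC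
A3 | alternative 3 | 4-oxo-1-(tert-butyldimethylsilyloxy)-decalin 7,8-acetonide with the C11 aldehyde on C9 | O=C1CC[C@H](O[Si](C)(C)C(C)(C)C)[C@@H]2[C@]1(C)C[C@H]3OC(C)(C)O[C@@]3(C)[C@@]2(C)C=O
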